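**Retrosynthetic overview**
1. Eremophilane numbering is used: ring A = C1–C5 and C10, ring B = C5–C10, C14 on C4, C15 on C5, β = face of C15. The plan rests on ring B. Its cis-8α,9α-diester is read as a former C8=C9 cyclohexene, so C6–C7 and C5–C10 are the two σ-bonds of a Diels–Alder reaction and C1–C4 (ring A) is the tether.
2. Endgame: remove both esters. O9 is traced back to the C2 carbonyl oxygen through a 2,9-bridged ketal made from the 8β,9β-epoxide. The C8 carbinol comes from its ketone, and the isopropenyl group from the C11 carbinol.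
3. The cis methyl pair C14/C15 is traced back to a γ-lactone C15(=O)–O–C14, which is opened by reduction, mesylation and hydride displacement.
4. An intramolecular [4+2] of a (7E,9Z)-triene, with an α-methylene-γ-butyrolactone as dienophile, forms rings A and B together in one step. The helper lactone ring exists before this step, and the 2,9-oxygen bridge is only temporary afterwards.
5. The triene comes from a Z-selective Wittig reaction (C9=C10) between a ketal-phosphonium salt and a γ-silyloxy enal. C4 is set by an Evans alkylation.

Key step: step 12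

Remark: the 9-hydroxy-2-ketone of the penultimate step is drawn open, although it can rest as its 2,9-hemiketal, which is the same compound in equilibrium.

**Step 1**
Reactants: 1 methyl 4-chloro-4-oxobutanoate; 2 ethene
Product: 3 methyl 6-chloro-4-oxohexanoate
Conditions: AlCl3 (2.2 equiv), ethene (1 atm), CH2Cl2, 0 °C → rt
Reagents that add atoms: none
Why: Friedel–Crafts-type acylation of an alkene, in which the acylium ion adds to ethene and chloride caps the chain; this is the standard entry to β-chloroethyl ketones, and the ester is inert.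

**Step 2**
Reactants: 3 methyl 6-chloro-4-oxohexanoate
Product: 4 methyl 3-[2-(2-chloroethyl)-1,3-dioxolan-2-yl]propanoate
Conditions: HOCH2CH2OH, p-TsOH (cat.), PhH, reflux (Dean–Stark)
Reagents that add atoms: ethane-1,2-diol OCCO
Why: Acid-catalysed ketalisation with azeotropic water removal works for γ-keto esters and β-chloro ketones alike, and the acidic medium keeps HCl from being eliminated.

**Step 3**
Reactants: 4 methyl 3-[2-(2-chloroethyl)-1,3-dioxolan-2-yl]propanoate
Product: 5 3-[2-(2-chloroethyl)-1,3-dioxolan-2-yl]propanoic acid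
Conditions: LiOH, THF/H2O, 0 °C → rt; then 1 M HCl to pH 4–5, 0 °C
Reagents that add atoms: lithium hydroxide [Li+].[OH-]
Why: In this ester saponification the primary chloride and the dioxolane tolerate cold LiOH, and the acid is released at a pH that spares the ketal.

**Step 4**
Reactants: 5 3-[2-(2-chloroethyl)-1,3-dioxolan-2-yl]propanoic acid; 6 (R)-4-benzyl-1,3-oxazolidin-2-one
Product: 8 (R)-4-benzyl-3-{3-[2-(2-chloroethyl)-1,3-dioxolan-2-yl]propanoyl}-1,3-oxazolidin-2-one, via mixed pivalic anhydride 7 (not isolated)
Conditions: PivCl, Et3N, THF, −20 °C; then 6, LiCl, −20 °C → rt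
Reagents that add atoms: none
Why: In this mixed-anhydride N-acylation of an Evans auxiliary, the hindered pivaloyl carbonyl steers attack to the wanted acyl group.

**Step 5**
Reactants: 8 N-acyl oxazolidinone; 9 tert-butyl bromoacetate
Product: 10 tert-butyl (3S)-3-[(R)-4-benzyl-2-oxo-1,3-oxazolidine-3-carbonyl]-4-[2-(2-chloroethyl)-1,3-dioxolan-2-yl]butanoate
Conditions: NaHMDS, THF, −78 °C; then 9, −78 → −40 °C
Reagents that add atoms: none
Why: In this Evans asymmetric alkylation the chelated sodium (Z)-enolate is attacked by the activated bromide on the face away from the benzyl group, which sets C4 as S, while the unactivated primary chloride does not react at −78 °C.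

**Step 6**
Reactants: 10 alkylated imide
Product: 12 (4S)-4-{[2-(2-chloroethyl)-1,3-dioxolan-2-yl]methyl}oxolan-2-one, via hydroxy ester 11 (not isolated)
Conditions: LiBH4, MeOH (1 equiv), THF, 0 °C; crude 11: CSA (cat.), PhMe, 70 °C
Reagents that add atoms: none
Why: Chemoselective LiBH4 reduction of the imide carbonyl leaves the tert-butyl ester untouched and releases the auxiliary, and acid-catalysed transesterification then closes the five-membered lactone without touching C4.

**Step 7**
Reactants: 12 chloro ketal lactone
Product: 14 phosphonium iodide of 12 (Ph3P+ on C10), via primary iodide 13 (not isolated)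
Conditions: NaI, PPh3, MeCN, reflux
Reagents that add atoms: sodium iodide [Na+].[I-]; triphenylphosphine c1ccc(cc1)P(c1ccccc1)c1ccccc1
Why: Finkelstein exchange is followed in the same flask by SN2 quaternisation of PPh3 at the unhindered primary carbon, as known for 2-(2-haloethyl)dioxolanes.

**Step 8**
Reactants: 15 2-methylbut-3-en-2-ol; 16 (E)-but-2-enal
Product: 17 (E)-4-hydroxy-4-methylpent-2-enal
Conditions: Hoveyda–Grubbs II (2 mol %), 16 (excess), CH2Cl2, 40 °C
Reagents that add atoms: none
Why: This olefin cross-metathesis of a tertiary allylic alcohol with an enal is E-selective under thermodynamic control and is driven by loss of propene.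

**Step 9**
Reactants: 17 (E)-4-hydroxy-4-methylpent-2-enal
Product: 18 (E)-4-methyl-4-(triethylsilyloxy)pent-2-enal
Conditions: TESOTf, 2,6-lutidine, CH2Cl2, −78 → 0 °C
Reagents that add atoms: triethylsilyl triflate CC[Si](CC)(CC)OS(=O)(=O)C(F)(F)F
Why: The triflate silylates the tertiary alcohol, and the enal cannot enolise because it has no γ-hydrogen.

**Step 10**
Reactants: 14 phosphonium iodide; 18 silyloxy enal
Product: 20 (4S)-4-({2-[(2Z,4E)-6-methyl-6-(triethylsilyloxy)hepta-2,4-dienyl]-1,3-dioxolan-2-yl}methyl)oxolan-2-one, via phosphonium ylide 19 (not isolated)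
Conditions: KHMDS (1.0 equiv), THF, −78 °C; then 18, −78 °C → rt
Reagents that add atoms: none
Why: The salt-free Wittig reaction of a non-stabilised ylide with an enal is kinetically Z-selective at the new C9=C10 bond, the E geometry of C7=C8 is carried over from 18, and one equivalent of base leaves the less acidic lactone alone.

**Step 11**
Reactants: 20 diene lactone
Product: 23 (4S)-3-methylidene-4-({2-[(2Z,4E)-6-methyl-6-(triethylsilyloxy)hepta-2,4-dienyl]-1,3-dioxolan-2-yl}methyl)oxolan-2-one, via Mannich base 21 (not isolated), via methiodide 22 (not isolated)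
Conditions: LDA, THF, −78 °C; CH2=NMe2+ I−, −78 °C → rt; crude 21: MeI, MeOH, rt; then aq NaHCO3, CH2Cl2, rt
Reagents that add atoms: N,N-dimethylmethyleneiminium iodide C=[N+](C)C.[I-]
Why: This lactone α-methylenation proceeds by a Mannich reaction of the lithium enolate with Eschenmoser's salt and Hofmann-type elimination of the methiodide, and bicarbonate is too mild to move the double bond into the ring, so C4 is kept.

**Step 12**
Reactants: 23 (7E,9Z)-triene with C2 dioxolane, 11-OTES and α-methylene lactone dienophile
Product: 24 tricyclic lactone (cis-fused eremophil-8-ene; 2,2-ethylenedioxy; 11-OTES; β-face lactone C15(=O)–O–C14; 10β-H; 7β side chain)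
Conditions: PhMe (0.005 M), BHT (cat.), degassed, base-washed sealed tube, 130 °C
Reagents that add atoms: none
Why: This is a concerted suprafacial thermal [4+2] cycloaddition in which the diene C7=C8–C9=C10 adds to C5=C6 and forms C6–C7 and C5–C10 in one event; the closest known type is the thermal intramolecular Diels–Alder reaction of 1,7,9-decatrienes carrying a (Z)-diene, here with an α-methylene-γ-butyrolactone, a proven dienophile. Ring B (C5–C10) closes as the cyclohexene of the cycloaddition itself, and ring A (C1–C5, C10) closes at the same moment because the chain C1–C4 already joins diene terminus C10 to dienophile carbon C5 (fused mode; the bridged mode would need a strained medium ring). C1 occupies the inside position on C10, so the chain reaches C5 only when C4 is exo and the lactone carbonyl C15 is endo, which makes H10 cis to C15 (cis-decalin), and the E geometry of C7=C8 places the side chain outside, hence cis to H10. In this geometry the C5 substituent is equatorial on the nascent chair of ring A and the site on C4 cis to it is axial and nearly eclipsed with it, so a free methyl on C4 would take the equatorial site and come out trans to C15; the five-membered lactone welds C14 to C15, makes the required arrangement the only possible one, and lets C10 bond only to the lactone face that bears C3, so that C4 alone fixes C5, C10 and C7. The conjugated carbonyl lowers the LUMO of the 1,1-disubstituted alkene, so the reaction should proceed near 130 °C, where the [1,5]-hydrogen shift from C1 to C7 that plagues (Z)-dienes is still slow. High dilution, BHT and base-washed glass guard against dimerisation, radical polymerisation of the methylene lactone and acid-induced loss of the dienylic silyl ether.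

**Step 13**
Reactants: 24 tricyclic lactone
Product: 25 14,15-diol of the 2,2-ethylenedioxy-11-OTES-eremophil-8-ene
Conditions: LiAlH4, THF, 0 °C
Reagents that add atoms: none
Why: Hydride reduction converts the lactone to the 1,4-diol, and the ketal, the silyl ether and the isolated alkene are inert.

**Step 14**
Reactants: 25 14,15-diol
Product: 26 14,15-bis(methanesulfonate)
Conditions: MsCl, Et3N, CH2Cl2, −20 → 0 °C
Reagents that add atoms: methanesulfonyl chloride CS(=O)(=O)Cl
Why: Sulfene-type mesylation is fast even at the neopentyl C15 hydroxyl, so both alcohols are capped in the cold before one can displace the other to give a cyclic ether.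

**Step 15**
Reactants: 26 bis(methanesulfonate)
Product: 27 2,2-ethylenedioxy-11-(triethylsilyloxy)-10βH-eremophil-8-ene (4β,5β-dimethyl; 7β side chain)
Conditions: LiEt3BH (excess), THF, reflux
Reagents that add atoms: none
Why: SN2 hydride displacement with Super-Hydride, the reagent of choice for hindered and neopentyl primary sulfonates, turns C14 and C15 into the cis methyl pair without change at C4 or C5.

**Step 16**
Reactants: 27 ketal silyl ether
Product: 28 11-hydroxy-10βH-eremophil-8-en-2-one
Conditions: 1 M HCl, THF, rt
Reagents that add atoms: water O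
Why: One acid hydrolysis removes both the dioxolane and the tertiary silyl ether, which is needed because in the folded cis-decalin the axial ketal oxygen on C2 lies under C9 exactly where O9 must go, and the freed carbonyl and carbinol are the control elements of the next steps.

**Step 17**
Reactants: 28 keto alcohol
Product: 30 2α,9α-epoxy-2β-methoxy-10βH-eremophilane-8β,11-diol (bridged methyl ketal), via β-epoxide 29 (not isolated)
Conditions: VO(acac)2 (cat.), t-BuOOH, PhH, rt → 40 °C; then MeOH, CSA (cat.), 0 °C → rt
Reagents that add atoms: tert-butyl hydroperoxide CC(C)(C)OO; methanol CO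
Why: Vanadium-catalysed epoxidation directed by the homoallylic C11 hydroxyl places the epoxide on the β face syn to the C7 side chain, and acid then triggers 5-exo, trans-diaxial (Fürst–Plattner) opening at C9 by the C2 carbonyl or hemiketal oxygen, the only nucleophile that can reach the concave α face, with methanol capping the oxocarbenium ion (the known cyclisation of γ,δ-epoxy ketones to cyclic ketals), which sets 9α-O, 8β-OH and C2.

**Step 18**
Reactants: 30 bridged ketal diol
Product: 31 2α,9α-epoxy-11-hydroxy-2β-methoxy-10βH-eremophilan-8-one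
Conditions: TPAP (cat.), NMO, 4 Å MS, CH2Cl2, rt
Reagents that add atoms: none
Why: Ley–Griffith oxidation of the only secondary alcohol under neutral conditions avoids retro-aldol cleavage or dehydration of the β-hydroxy ketone, and C7 keeps its favoured equatorial side chain.

**Step 19**
Reactants: 31 8-ketone
Product: 32 2α,9α-epoxy-2β-methoxy-10βH-eremophilane-8α,11-diol
Conditions: Me4NBH(OAc)3, MeCN/AcOH, −30 °C
Reagents that add atoms: none
Why: In this Evans–Saksena hydroxyl-directed reduction the borohydride bound to O11, which can only sit on the β side of the equatorial C7–C11 bond, delivers hydride to the β face of C8 and gives the equatorial 8α-alcohol.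

**Step 20**
Reactants: 32 8α,11-diol
Product: 33 8α-acetoxy-2α,9α-epoxy-2β-methoxy-10βH-eremophilan-11-ol
Conditions: Ac2O, pyridine, DMAP (cat.), CH2Cl2, rt
Reagents that add atoms: acetic anhydride CC(=O)OC(C)=O
Why: DMAP-catalysed acetylation distinguishes the secondary 8α-hydroxyl from the tertiary C11 carbinol.

**Step 21**
Reactants: 33 acetoxy carbinol
Product: 34 8α-acetoxy-2α,9α-epoxy-2β-methoxy-10βH-eremophil-11-ene
Conditions: SOCl2, pyridine, −10 → 0 °C
Reagents that add atoms: none
Why: E2-type dehydration through the chlorosulfite takes one of six exposed methyl hydrogens rather than the hindered axial H7, and the alternative C7=C11 alkene would suffer A(1,3) strain with the equatorial 8-acetate.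

**Step 22**
Reactants: 34 bridged ketal
Product: 35 8α-acetoxy-9α-hydroxy-10βH-eremophil-11-en-2-one
Conditions: AcOH/THF/H2O, 40 °C
Reagents that add atoms: water O
Why: Mild hydrolysis of the mixed ketal cleaves only C2–O bonds, so the C2 ketone returns and O9 stays on C9 in its α configuration.

**Step 23**
Reactants: 35 hydroxy ketone; 36 3-methylbut-2-enoyl chloride
Product: 37 8α-acetoxy-9α-(3-methylbut-2-enoyloxy)-10βH-eremophil-11-en-2-one (CNP0150397.1)
Conditions: 36, DMAP, pyridine, CH2Cl2, 0 → 40 °C
Reagents that add atoms: none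
Why: DMAP-catalysed acylation of the secondary 9α-hydroxyl of the open keto alcohol drains the hemiketal equilibrium, and pyridine is too weak a base to form the vinylketene that would deconjugate the senecioyl group.

**Compound list**
1 | methyl 4-chloro-4-oxobutanoate | COC(=O)CCC(=O)Cl | starting material
2 | ethene | C=C | starting material
3 | methyl 6-chloro-4-oxohexanoate | COC(=O)CCC(=O)CCCl | intermediate
4 | methyl 3-[2-(2-chloroethyl)-1,3-dioxolan-2-yl]propanoate | COC(=O)CCC1(CCCl)OCCO1 | intermediate
5 | 3-[2-(2-chloroethyl)-1,3-dioxolan-2-yl]propanoic acid | OC(=O)CCC1(CCCl)OCCO1 | intermediate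
6 | (R)-4-benzyl-1,3-oxazolidin-2-one | O=C1N[C@H](Cc2ccccc2)CO1 | starting material
7 | mixed pivalic anhydride of 5 | CC(C)(C)C(=O)OC(=O)CCC1(CCCl)OCCO1 | intermediate
8 | N-acyl oxazolidinone | O=C(CCC1(CCCl)OCCO1)N2[C@H](Cc3ccccc3)COC2=O | intermediate
9 | tert-butyl bromoacetate | CC(C)(C)OC(=O)CBr | starting material
10 | alkylated imide (C4 = S) | O=C([C@H](CC(=O)OC(C)(C)C)CC1(CCCl)OCCO1)N2[C@H](Cc3ccccc3)COC2=O | intermediate
11 | tert-butyl (3S)-4-[2-(2-chloroethyl)-1,3-dioxolan-2-yl]-3-(hydroxymethyl)butanoate | OC[C@H](CC(=O)OC(C)(C)C)CC1(CCCl)OCCO1 | intermediate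
12 | (4S)-4-{[2-(2-chloroethyl)-1,3-dioxolan-2-yl]methyl}oxolan-2-one | O=C1C[C@H](CC2(CCCl)OCCO2)CO1 | intermediate
13 | iodide corresponding to 12 | O=C1C[C@H](CC2(CCI)OCCO2)CO1 | intermediate
14 | phosphonium iodide | O=C1C[C@H](CC2(CC[P+](c3ccccc3)(c3ccccc3)c3ccccc3)OCCO2)CO1.[I-] | intermediate
15 | 2-methylbut-3-en-2-ol | C=CC(C)(C)O | starting material
16 | (E)-but-2-enal | C/C=C/C=O | starting material
17 | (E)-4-hydroxy-4-methylpent-2-enal | CC(C)(O)/C=C/C=O | intermediate
18 | (E)-4-methyl-4-(triethylsilyloxy)pent-2-enal | CC(C)(O[Si](CC)(CC)CC)/C=C/C=O | intermediate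
19 | phosphonium ylide from 14 | O=C1C[C@H](CC2(CC=P(c3ccccc3)(c3ccccc3)c3ccccc3)OCCO2)CO1 | intermediate
20 | (9Z,7E)-diene lactone | O=C1C[C@H](CC2(C/C=C\C=C\C(C)(C)O[Si](CC)(CC)CC)OCCO2)CO1 | intermediate
21 | trans-α-(dimethylaminomethyl) lactone | O=C1[C@@H](CN(C)C)[C@H](CC2(C/C=C\C=C\C(C)(C)O[Si](CC)(CC)CC)OCCO2)CO1 | intermediate
22 | methiodide of 21 | O=C1[C@@H](C[N+](C)(C)C)[C@H](CC2(C/C=C\C=C\C(C)(C)O[Si](CC)(CC)CC)OCCO2)CO1.[I-] | intermediate
23 | (7E,9Z)-triene, α-methylene lactone (cycloaddition precursor) | O=C1C(=C)[C@H](CC2(C/C=C\C=C\C(C)(C)O[Si](CC)(CC)CC)OCCO2)CO1 | intermediate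
24 | tricyclic lactone (cycloadduct) | CC(C)(O[Si](CC)(CC)CC)[C@H]1C[C@@]2(C(=O)OC4)[C@H](CC3(OCCO3)C[C@@H]24)C=C1 | intermediate
25 | 14,15-diol | CC(C)(O[Si](CC)(CC)CC)[C@H]1C[C@@]2(CO)[C@H](CC3(OCCO3)C[C@@H]2CO)C=C1 | intermediate
26 | 14,15-bis(methanesulfonate) | CC(C)(O[Si](CC)(CC)CC)[C@H]1C[C@@]2(COS(C)(=O)=O)[C@H](CC3(OCCO3)C[C@@H]2COS(C)(=O)=O)C=C1 | intermediate
27 | 2,2-ethylenedioxy-11-(triethylsilyloxy)-10βH-eremophil-8-ene | CC(C)(O[Si](CC)(CC)CC)[C@H]1C[C@@]2(C)[C@H](CC3(OCCO3)C[C@@H]2C)C=C1 | intermediate
28 | 11-hydroxy-10βH-eremophil-8-en-2-one | CC(C)(O)[C@H]1C[C@@]2(C)[C@H](CC(=O)C[C@@H]2C)C=C1 | intermediate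
29 | 8β,9β-epoxy-11-hydroxy-10βH-eremophilan-2-one | CC(C)(O)[C@H]1C[C@@]2(C)[C@H](CC(=O)C[C@@H]2C)[C@H]3O[C@@H]13 | intermediate
30 | 2α,9α-epoxy-2β-methoxy-10βH-eremophilane-8β,11-diol | CC(C)(O)[C@H]1C[C@@]2(C)[C@H](C[C@]3(OC)C[C@@H]2C)[C@H](O3)[C@H]1O | intermediate
31 | 2α,9α-epoxy-11-hydroxy-2β-methoxy-10βH-eremophilan-8-one | CC(C)(O)[C@H]1C[C@@]2(C)[C@H](C[C@]3(OC)C[C@@H]2C)[C@H](O3)C1=O | intermediate
32 | 2α,9α-epoxy-2β-methoxy-10βH-eremophilane-8α,11-diol | CC(C)(O)[C@H]1C[C@@]2(C)[C@H](C[C@]3(OC)C[C@@H]2C)[C@H](O3)[C@@H]1O | intermediate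
33 | 8α-acetate of 32 | CC(C)(O)[C@H]1C[C@@]2(C)[C@H](C[C@]3(OC)C[C@@H]2C)[C@H](O3)[C@@H]1OC(C)=O | intermediate
34 | 8α-acetoxy-2α,9α-epoxy-2β-methoxy-10βH-eremophil-11-ene | C=C(C)[C@H]1C[C@@]2(C)[C@H](C[C@]3(OC)C[C@@H]2C)[C@H](O3)[C@@H]1OC(C)=O | intermediate
35 | 8α-acetoxy-9α-hydroxy-10βH-eremophil-11-en-2-one | C=C(C)[C@H]1C[C@@]2(C)[C@H](CC(=O)C[C@@H]2C)[C@H](O)[C@@H]1OC(C)=O | intermediate
36 | 3-methylbut-2-enoyl chloride | CC(C)=CC(=O)Cl | starting material
37 | CNP0150397.1 | C=C(C)[C@H]1C[C@@]2(C)[C@H](CC(=O)C[C@@H]2C)[C@H](OC(=O)C=C(C)C)[C@@H]1OC(C)=O | target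

**Step count**
Total steps: 23. Longest linear sequence: 21 (steps 1–7 and 10–23).

**Steps most likely to fail**

1. **Step 12.** The cycloaddition may be too slow at temperatures where the (Z)-diene survives. Reaching the s-cis form costs strain, and C14 presses against the axial ketal oxygen on C2 in the transition state. [1,5]-Hydrogen migration, geometric isomerisation of the diene or polymerisation of the methylene lactone could then take over.
   Fallback, from 23 back to 24:
   - The silyl group is removed with Et3N·3HF to give the triene alcohol F1.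
   - Its bromomagnesium alkoxide (MeMgBr, 1 equiv, PhMe, −78 → 50 °C) carries an internal Lewis acid that can bind the endo lactone carbonyl from the C7 side chain. This is a metal-templated Diels–Alder reaction of a dienol.
   - The dienophile is thus activated without free acid, which would ionise the dienyl carbinol or the ketal, and the smaller C7 group eases bonding at C7.
   - The hydroxy lactone adduct F2 is resilylated (TESOTf, 2,6-lutidine) to 24.

2. **Step 17.** Oxygen delivery from vanadium bound to a hindered tertiary homoallylic alcohol may be sluggish or poorly face-selective. External methanol may also open the epoxide before the C2 oxygen does.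
   Fallback, from 28 back to 31:
   - Iodoketalisation is run with N-iodosuccinimide in MeOH/CH2Cl2 at −20 °C. Iodonium formation is reversible, and only the β-iodonium ion can be opened at C9 by the C2 oxygen, so no directing group is needed. This gives the iodo ketal F3.
   - Tin-hydride-mediated radical oxygenation (Bu3SnH, air, PhMe; then PPh3) replaces iodine by hydroxyl.
   - Whichever C8 epimers form (30 and 32) are oxidised as in step 18 to 31.

3. **Step 23.** Acylation of the concave, hindered 9α-hydroxyl, which may rest as the hemiketal, may stall. Forcing conditions then invite deconjugation of the acyl group or acyl migration.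
   Fallback, from 35 back to 37:
   - The vinylketene pathway is used on purpose. Compound 36 with Et3N (CH2Cl2, −20 °C → rt) gives isopropenylketene, a small and flat acylating agent that adds hindered alcohols.
   - This affords the 3-methylbut-3-enoate F4.
   - Catalytic DBU in CH2Cl2 then moves the double bond into conjugation to give 37.

**Further compounds**
F1 | step 12 | triene alcohol (23 without the silyl group) | O=C1C(=C)[C@H](CC2(C/C=C\C=C\C(C)(C)O)OCCO2)CO1
F2 | step 12 | hydroxy lactone adduct (24 without the silyl group) | CC(C)(O)[C@H]1C[C@@]2(C(=O)OC4)[C@H](CC3(OCCO3)C[C@@H]24)C=C1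
F3 | step 17 | 8β-iodo-2α,9α-epoxy-2β-methoxy-10βH-eremophilan-11-ol | CC(C)(O)[C@H]1C[C@@]2(C)[C@H](C[C@]3(OC)C[C@@H]2C)[C@H](O3)[C@H]1I
F4 | step 23 | 8α-acetoxy-9α-(3-methylbut-3-enoyloxy)-10βH-eremophil-11-en-2-one | C=C(C)[C@H]1C[C@@]2(C)[C@H](CC(=O)C[C@@H]2C)[C@H](OC(=O)CC(C)=C)[C@@H]1OC(C)=O
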